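## Retrosynthetic overview

1. Locants used below: ring C1 (O‑angelate), C2=C3(CH3), C4 (OAc), C5H2, C6 (carries the chain); chain C7 (CH3), C8, C9 (OAc), C10=C11. Target ⇐ bis‑acetylation of the diol from one CBS reduction of a C4/C9 diketone ⇐ C1 angelate of a 4‑hydroxy enone ⇐ a 1‑methoxy‑1,3‑diene oxidised at its far terminus.
2. Key disconnection C6–C7: anionic oxy‑Cope rearrangement. The chain head is first hung on ring C2 through a C2–C9 bond that is absent from the target; the [3,3] shift trades this bond for C6–C7.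
3. Enabling feature: with the ring drawn as the C1=C2–C3(CH3)=C4(OCH3) dienol ether, C9(=O)–C8–C7–C6–C1=C2 is a δ,ε‑unsaturated carbonyl array (the oxy‑Cope retron). Ring plus C9 then map onto 3‑methoxy‑2‑methylbenzoic acid (CO2H carbon = C9, OCH3 carbon = C4, CH3 carbon = C3).
4. Ring order: the carbocycle is the only ring; it is taken from the arene by Birch dearomatisation before the key step, and no ring is closed afterwards.
5. Stereochemistry: C2 (resolved) → C6 by suprafacial transfer; C7 by the chair transition state; C1 by epoxidation anti to the chain; C4 and C9 by reagent‑controlled reduction.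

Key step: step 5

Assumption: a lipase can be found for step 3 that hydrolyses the (S)‑ester and leaves the (R)‑ester; this enantiopreference has to be confirmed by screening.

## Route

Step 1
Reactants: 1 3‑methoxy‑2‑methylbenzoic acid
Product: 2 rac‑3‑methoxy‑2‑methylcyclohexa‑2,5‑diene‑1‑carboxylic acid
Conditions: Li, NH3(l)/THF, −78 → −33 °C; NH4Cl; cold dilute acid to pH 4
Reagents that add atoms: none
Why: Birch reduction of a benzoate (1,4‑reduction with protonation at the ipso and para carbons) leaves the OCH3‑ and CH3‑bearing carbons on one double bond and places the carboxyl‑bearing sp3 carbon between the two alkenes; the new stereocentre is formed racemic.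

Step 2
Reactants: 2 rac‑3‑methoxy‑2‑methylcyclohexa‑2,5‑diene‑1‑carboxylic acid
Product: 3 methyl rac‑3‑methoxy‑2‑methylcyclohexa‑2,5‑diene‑1‑carboxylate
Conditions: TMSCHN2, PhMe/MeOH, 0 °C
Reagents that add atoms: trimethylsilyldiazomethane, C[Si](C)(C)C=[N+]=[N-]
Why: O‑methylation of the acid by a diazoalkane under neutral conditions spares the acid‑labile enol ether and the base‑labile doubly allylic α‑position; no stereocentre is touched.

Step 3
Reactants: 3 methyl rac‑3‑methoxy‑2‑methylcyclohexa‑2,5‑diene‑1‑carboxylate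
Product: 4 methyl (1R)‑3‑methoxy‑2‑methylcyclohexa‑2,5‑diene‑1‑carboxylate
Conditions: lipase from a commercial panel (one that leaves the (R)‑ester), phosphate buffer pH 7.2/MTBE, 25 °C, to ca. 55% conversion; unreacted ester recovered
Reagents that add atoms: none
Why: Lipase‑catalysed kinetic resolution by enantioselective hydrolysis of an α‑branched ester at neutral pH, where neither the enol ether nor the α‑stereocentre is labile, should return the slower (R)‑ester enantioenriched; this is the source of all absolute configuration.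

Step 4
Reactants: 4 methyl (1R)‑3‑methoxy‑2‑methylcyclohexa‑2,5‑diene‑1‑carboxylate; 5 (Z)‑1‑bromoprop‑1‑ene
Product: 8 (1RS,2Z)‑1‑[(1R)‑3‑methoxy‑2‑methylcyclohexa‑2,5‑dien‑1‑yl]but‑2‑en‑1‑ol, via (Z)‑prop‑1‑enyllithium 6 (not isolated), via dienyl aldehyde 7 (not isolated)
Conditions: 5, t‑BuLi (2 equiv), Et2O, −78 °C; separately 4, DIBAL‑H (1.05 equiv), CH2Cl2, −78 °C, then the alkenyllithium solution, −78 → −40 °C; aq. Rochelle salt
Reagents that add atoms: none
Why: One‑pot DIBAL‑H half‑reduction and alkenyllithium addition, in which the aluminium hemiacetal releases the enolisable aldehyde only as it is trapped at −78 °C and so protects the doubly allylic stereocentre from epimerisation; the Br/Li exchange keeps the (Z) geometry and the new carbinol centre is left uncontrolled because it becomes the aldehyde carbon in step 5.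

Step 5
Reactants: 8 (1RS,2Z)‑1‑[(1R)‑3‑methoxy‑2‑methylcyclohexa‑2,5‑dien‑1‑yl]but‑2‑en‑1‑ol
Product: 11 (3R)‑3‑[(1S)‑5‑methoxy‑4‑methylcyclohexa‑2,4‑dien‑1‑yl]butanal, via potassium alkoxide 9 (not isolated), via potassium enolate 10 (not isolated)
Conditions: KH, 18‑crown‑6, THF, 0 → 25 °C; then sat. aq. NH4Cl, −78 °C
Reagents that add atoms: none
Why: Anionic oxy‑Cope rearrangement ([3,3] shift of a 1,5‑dien‑3‑olate), of the type known for the carbinols made from pentadienyl anions and carbonyl compounds: the potassium alkoxide weakens the C2–C9 bond and the 1,5‑diene C6=C1–C2–C9–C8=C7 reorganises through a chair transition state to the aldehyde enolate, with a new C6–C7 bond and the conjugated C1=C2–C3=C4 dienol ether as driving force. No ring is closed; the six‑membered chair exists only in the transition state. C6 is set by suprafacial transfer across the C6=C1–C2 allyl unit, so (R) at C2 becomes (S) at C6; C7 is set by the chair with the (Z)‑methyl pseudoaxial, the boat being disfavoured because it would push this methyl over the ring CH2, and together they give the (6S,7R) array. Both carbinol epimers should converge, because the carbinol carbon carries only H and O− and ends as the sp2 aldehyde carbon. The step needs regioselectivity between the two ring alkenes flanking C2, and the substrate secures it: the other alkene is the tetrasubstituted enol ether, whose OCH3‑bearing terminus would have to become a quaternary centre. It also needs the concerted shift to outrun fragmentation to a cyclohexadienyl anion, which the crown‑ether‑separated alkoxide at 0–25 °C should favour.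

Step 6
Reactants: 11 (3R)‑3‑[(1S)‑5‑methoxy‑4‑methylcyclohexa‑2,4‑dien‑1‑yl]butanal; 12 (2‑methylprop‑1‑en‑1‑yl)magnesium bromide
Product: 13 (4RS,6R)‑6‑[(1S)‑5‑methoxy‑4‑methylcyclohexa‑2,4‑dien‑1‑yl]‑2‑methylhept‑2‑en‑4‑ol
Conditions: THF, −78 → 0 °C; sat. aq. NH4Cl
Reagents that add atoms: none
Why: Grignard 1,2‑addition to the aldehyde completes the carbon skeleton; the carbinol centre is not controlled because it is oxidised in step 7.

Step 7
Reactants: 13 (4RS,6R)‑6‑[(1S)‑5‑methoxy‑4‑methylcyclohexa‑2,4‑dien‑1‑yl]‑2‑methylhept‑2‑en‑4‑ol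
Product: 14 (6R)‑6‑[(1S)‑5‑methoxy‑4‑methylcyclohexa‑2,4‑dien‑1‑yl]‑2‑methylhept‑2‑en‑4‑one
Conditions: Dess–Martin periodinane, pyridine, CH2Cl2, 0 °C
Reagents that add atoms: none
Why: Dess–Martin oxidation of the allylic alcohol, buffered with pyridine so that the dienol ether is not hydrolysed; the conjugation created deactivates the isobutenyl double bond towards the electrophilic oxidant of step 8.

Step 8
Reactants: 14 (6R)‑6‑[(1S)‑5‑methoxy‑4‑methylcyclohexa‑2,4‑dien‑1‑yl]‑2‑methylhept‑2‑en‑4‑one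
Product: 16 (4S,5S)‑4‑hydroxy‑2‑methyl‑5‑[(2R)‑6‑methyl‑4‑oxohept‑5‑en‑2‑yl]cyclohex‑2‑en‑1‑one, via anti‑epoxide 15 (not isolated)
Conditions: DMDO (acetone), CH2Cl2, −78 °C; then H2O, PPTS (cat.), 0 °C
Reagents that add atoms: dimethyldioxirane, CC1(C)OO1; water, O
Why: Oxidation of a 1‑alkoxy‑1,3‑diene at its remote double bond (the dienol ether to γ‑hydroxy enone conversion with peracids or dioxiranes): the electrophilic oxygen should attack the terminal C1=C2 bond on the face opposite the chain on the neighbouring C6, setting C1–O trans to C6 (1S), and aqueous acid opens the vinylogous epoxy enol ether to the 4‑hydroxy enone with loss of methanol.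

Step 9
Reactants: 16 (4S,5S)‑4‑hydroxy‑2‑methyl‑5‑[(2R)‑6‑methyl‑4‑oxohept‑5‑en‑2‑yl]cyclohex‑2‑en‑1‑one; 17 angelic acid, (2Z)‑2‑methylbut‑2‑enoic acid
Product: 19 (1S,6S)‑3‑methyl‑6‑[(2R)‑6‑methyl‑4‑oxohept‑5‑en‑2‑yl]‑4‑oxocyclohex‑2‑en‑1‑yl (2Z)‑2‑methylbut‑2‑enoate, via mixed anhydride 18 (not isolated)
Conditions: 17, 2,4,6‑Cl3C6H2COCl, Et3N, PhMe, 25 °C; then 16, 75 °C
Reagents that add atoms: none
Why: Acylation of the single hydroxyl group with the preformed mixed anhydride (Yamaguchi‑type, no DMAP), chosen because it avoids Z to E isomerisation of angelates to tiglates; the configuration at C1 is retained.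

Step 10
Reactants: 19 (1S,6S)‑3‑methyl‑6‑[(2R)‑6‑methyl‑4‑oxohept‑5‑en‑2‑yl]‑4‑oxocyclohex‑2‑en‑1‑yl (2Z)‑2‑methylbut‑2‑enoate
Product: 20 (1S,4R,6S)‑4‑hydroxy‑6‑[(2R,4R)‑4‑hydroxy‑6‑methylhept‑5‑en‑2‑yl]‑3‑methylcyclohex‑2‑en‑1‑yl (2Z)‑2‑methylbut‑2‑enoate
Conditions: (S)‑Me‑CBS, catecholborane, PhMe, −78 °C; MeOH
Reagents that add atoms: none
Why: Corey–Bakshi–Shibata reduction of both enones in one operation: in each ketone the alkenyl arm is the large group and the CH2 arm the small one, so the (S)‑catalyst should deliver hydride to give 4R in the ring and 9R in the chain, while catecholborane at −78 °C leaves the ester and the alkenes alone.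

Step 11
Reactants: 20 (1S,4R,6S)‑4‑hydroxy‑6‑[(2R,4R)‑4‑hydroxy‑6‑methylhept‑5‑en‑2‑yl]‑3‑methylcyclohex‑2‑en‑1‑yl (2Z)‑2‑methylbut‑2‑enoate
Product: 21 (1S,4R,6S)‑4‑acetoxy‑6‑[(2R,4R)‑4‑acetoxy‑6‑methylhept‑5‑en‑2‑yl]‑3‑methylcyclohex‑2‑en‑1‑yl (2Z)‑2‑methylbut‑2‑enoate
Conditions: Ac2O, pyridine, DMAP (cat.), CH2Cl2, 0 → 25 °C
Reagents that add atoms: acetic anhydride, CC(=O)OC(C)=O
Why: DMAP‑catalysed acetylation of the two secondary allylic alcohols; no stereocentre is affected and the product is the target.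

## Compound list

1 | 3‑methoxy‑2‑methylbenzoic acid | COc1cccc(C(O)=O)c1C | starting material
2 | rac‑3‑methoxy‑2‑methylcyclohexa‑2,5‑diene‑1‑carboxylic acid | OC(=O)C1C=CCC(OC)=C1C | intermediate
3 | methyl rac‑3‑methoxy‑2‑methylcyclohexa‑2,5‑diene‑1‑carboxylate | COC(=O)C1C=CCC(OC)=C1C | intermediate
4 | methyl (1R)‑3‑methoxy‑2‑methylcyclohexa‑2,5‑diene‑1‑carboxylate | COC(=O)[C@@H]1C=CCC(OC)=C1C | intermediate
5 | (Z)‑1‑bromoprop‑1‑ene | C/C=C\Br | starting material
6 | (Z)‑prop‑1‑enyllithium | C/C=C\[Li] | intermediate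
7 | (1R)‑3‑methoxy‑2‑methylcyclohexa‑2,5‑diene‑1‑carbaldehyde | O=C[C@@H]1C=CCC(OC)=C1C | intermediate
8 | (1RS,2Z)‑1‑[(1R)‑3‑methoxy‑2‑methylcyclohexa‑2,5‑dien‑1‑yl]but‑2‑en‑1‑ol | C/C=C\C(O)[C@@H]1C=CCC(OC)=C1C | intermediate
9 | potassium alkoxide of 8 | C/C=C\C([O-])[C@@H]1C=CCC(OC)=C1C.[K+] | intermediate
10 | potassium enolate of 11 | COC1=C(C)C=C[C@@H](C1)[C@H](C)C=C[O-].[K+] | intermediate
11 | (3R)‑3‑[(1S)‑5‑methoxy‑4‑methylcyclohexa‑2,4‑dien‑1‑yl]butanal | COC1=C(C)C=C[C@@H](C1)[C@H](C)CC=O | intermediate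
12 | (2‑methylprop‑1‑en‑1‑yl)magnesium bromide | CC(C)=C[Mg]Br | starting material
13 | (4RS,6R)‑6‑[(1S)‑5‑methoxy‑4‑methylcyclohexa‑2,4‑dien‑1‑yl]‑2‑methylhept‑2‑en‑4‑ol | COC1=C(C)C=C[C@@H](C1)[C@H](C)CC(O)C=C(C)C | intermediate
14 | (6R)‑6‑[(1S)‑5‑methoxy‑4‑methylcyclohexa‑2,4‑dien‑1‑yl]‑2‑methylhept‑2‑en‑4‑one | COC1=C(C)C=C[C@@H](C1)[C@H](C)CC(=O)C=C(C)C | intermediate
15 | (6R)‑6‑[(1S,2S,6R)‑4‑methoxy‑5‑methyl‑7‑oxabicyclo[4.1.0]hept‑4‑en‑2‑yl]‑2‑methylhept‑2‑en‑4‑one (epoxide oxygen on the ring face opposite the chain) | COC1=C(C)[C@H]2O[C@H]2[C@@H](C1)[C@H](C)CC(=O)C=C(C)C | intermediate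
16 | (4S,5S)‑4‑hydroxy‑2‑methyl‑5‑[(2R)‑6‑methyl‑4‑oxohept‑5‑en‑2‑yl]cyclohex‑2‑en‑1‑one | O[C@@H]1C=C(C)C(=O)C[C@H]1[C@H](C)CC(=O)C=C(C)C | intermediate
17 | angelic acid, (2Z)‑2‑methylbut‑2‑enoic acid | C/C=C(/C)C(O)=O | starting material
18 | (2Z)‑2‑methylbut‑2‑enoic 2,4,6‑trichlorobenzoic anhydride | C/C=C(/C)C(=O)OC(=O)c1c(Cl)cc(Cl)cc1Cl | intermediate
19 | (1S,6S)‑3‑methyl‑6‑[(2R)‑6‑methyl‑4‑oxohept‑5‑en‑2‑yl]‑4‑oxocyclohex‑2‑en‑1‑yl (2Z)‑2‑methylbut‑2‑enoate | C/C=C(/C)C(=O)O[C@@H]1C=C(C)C(=O)C[C@H]1[C@H](C)CC(=O)C=C(C)C | intermediate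
20 | (1S,4R,6S)‑4‑hydroxy‑6‑[(2R,4R)‑4‑hydroxy‑6‑methylhept‑5‑en‑2‑yl]‑3‑methylcyclohex‑2‑en‑1‑yl (2Z)‑2‑methylbut‑2‑enoate | C/C=C(/C)C(=O)O[C@@H]1C=C(C)[C@H](O)C[C@H]1[C@H](C)C[C@H](C=C(C)C)O | intermediate
21 | (1S,4R,6S)‑4‑acetoxy‑6‑[(2R,4R)‑4‑acetoxy‑6‑methylhept‑5‑en‑2‑yl]‑3‑methylcyclohex‑2‑en‑1‑yl (2Z)‑2‑methylbut‑2‑enoate | C/C=C(/C)C(=O)O[C@@H]1C=C(C)[C@H](OC(C)=O)C[C@H]1[C@H](C)C[C@H](C=C(C)C)OC(C)=O | target

Total step count: 11. Longest linear sequence: 11 steps (1 → 21).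

## Steps most likely to fail

Step 3. The enzyme may discriminate the enantiomers too weakly, since the two groups flanking the stereocentre differ only as CH= and C(CH3)=, and the recovered ester would then be of low enantiomeric purity. The fallback sets out from acid 2 and is a classical resolution: crystallisation with 1‑phenylethylamine (of the enantiomeric series that precipitates the (R)‑acid) from EtOAc should give the less soluble diastereomeric salt 1‑phenylethanaminium (1R)‑3‑methoxy‑2‑methylcyclohexa‑2,5‑diene‑1‑carboxylate F1 (one trial crystallisation settles the choice of amine enantiomer). Partition between cold aqueous NaHSO4 and EtOAc frees (1R)‑3‑methoxy‑2‑methylcyclohexa‑2,5‑diene‑1‑carboxylic acid F2, and esterification with TMSCHN2 as in step 2 returns to the route at ester 4.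

Step 8. The side chain on C6 may shield its face of the diene too little, so that the dioxirane attacks both faces, and some oxidant may also be lost to attack at the enol ether double bond. The fallback sets out from 14 and uses the wrong‑face product instead of discarding it. The C1 epimer (4R,5S)‑4‑hydroxy‑2‑methyl‑5‑[(2R)‑6‑methyl‑4‑oxohept‑5‑en‑2‑yl]cyclohex‑2‑en‑1‑one F3 is esterified with angelic acid 17 under Mitsunobu conditions (PPh3, DIAD, PhMe, 0 °C), which inverts C1. Both epimers then converge, and the route is rejoined at angelate 19.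

Step 10. At the ring ketone the inherent preference of this carvone‑type enone for axial hydride delivery (hydroxyl cis to the chain) opposes the catalyst, so the C4 epimer may dominate while C9 is reduced correctly. The fallback sets out from 14 and separates the two reductions.
- (S)‑Me‑CBS/catecholborane reduces the only ketone present to (4R,6R)‑6‑[(1S)‑5‑methoxy‑4‑methylcyclohexa‑2,4‑dien‑1‑yl]‑2‑methylhept‑2‑en‑4‑ol F4.
- Ac2O/pyridine/DMAP gives (4R,6R)‑6‑[(1S)‑5‑methoxy‑4‑methylcyclohexa‑2,4‑dien‑1‑yl]‑2‑methylhept‑2‑en‑4‑yl acetate F5.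
- DMDO and then aqueous acid, as in step 8, give (4R,6R)‑6‑[(1S,2S)‑2‑hydroxy‑4‑methyl‑5‑oxocyclohex‑3‑en‑1‑yl]‑2‑methylhept‑2‑en‑4‑yl acetate F6; the dienol ether is far more nucleophilic than the allylic‑acetate alkene.
- Angeloylation as in step 9 gives (1S,6S)‑6‑[(2R,4R)‑4‑acetoxy‑6‑methylhept‑5‑en‑2‑yl]‑3‑methyl‑4‑oxocyclohex‑2‑en‑1‑yl (2Z)‑2‑methylbut‑2‑enoate F7.
- Luche reduction (NaBH4, CeCl3, MeOH, −78 °C) now works with the substrate bias and gives (1S,4S,6S)‑6‑[(2R,4R)‑4‑acetoxy‑6‑methylhept‑5‑en‑2‑yl]‑4‑hydroxy‑3‑methylcyclohex‑2‑en‑1‑yl (2Z)‑2‑methylbut‑2‑enoate F8.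
- A Mitsunobu reaction with acetic acid (PPh3, DIAD) inverts C4 and installs the acetate, arriving at target 21.

## Further compounds

F1 | step 3 | 1‑phenylethanaminium (1R)‑3‑methoxy‑2‑methylcyclohexa‑2,5‑diene‑1‑carboxylate (hand of the amine not drawn) | [O-]C(=O)[C@@H]1C=CCC(OC)=C1C.CC([NH3+])c1ccccc1
F2 | step 3 | (1R)‑3‑methoxy‑2‑methylcyclohexa‑2,5‑diene‑1‑carboxylic acid | OC(=O)[C@@H]1C=CCC(OC)=C1C
F3 | step 8 | (4R,5S)‑4‑hydroxy‑2‑methyl‑5‑[(2R)‑6‑methyl‑4‑oxohept‑5‑en‑2‑yl]cyclohex‑2‑en‑1‑one | O[C@H]1C=C(C)C(=O)C[C@H]1[C@H](C)CC(=O)C=C(C)C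
F4 | step 10 | (4R,6R)‑6‑[(1S)‑5‑methoxy‑4‑methylcyclohexa‑2,4‑dien‑1‑yl]‑2‑methylhept‑2‑en‑4‑ol | COC1=C(C)C=C[C@@H](C1)[C@H](C)C[C@H](C=C(C)C)O
F5 | step 10 | (4R,6R)‑6‑[(1S)‑5‑methoxy‑4‑methylcyclohexa‑2,4‑dien‑1‑yl]‑2‑methylhept‑2‑en‑4‑yl acetate | COC1=C(C)C=C[C@@H](C1)[C@H](C)C[C@H](C=C(C)C)OC(C)=O
F6 | step 10 | (4R,6R)‑6‑[(1S,2S)‑2‑hydroxy‑4‑methyl‑5‑oxocyclohex‑3‑en‑1‑yl]‑2‑methylhept‑2‑en‑4‑yl acetate | O[C@@H]1C=C(C)C(=O)C[C@H]1[C@H](C)C[C@H](C=C(C)C)OC(C)=O
F7 | step 10 | (1S,6S)‑6‑[(2R,4R)‑4‑acetoxy‑6‑methylhept‑5‑en‑2‑yl]‑3‑methyl‑4‑oxocyclohex‑2‑en‑1‑yl (2Z)‑2‑methylbut‑2‑enoate | C/C=C(/C)C(=O)O[C@@H]1C=C(C)C(=O)C[C@H]1[C@H](C)C[C@H](C=C(C)C)OC(C)=O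
F8 | step 10 | (1S,4S,6S)‑6‑[(2R,4R)‑4‑acetoxy‑6‑methylhept‑5‑en‑2‑yl]‑4‑hydroxy‑3‑methylcyclohex‑2‑en‑1‑yl (2Z)‑2‑methylbut‑2‑enoate | C/C=C(/C)C(=O)O[C@@H]1C=C(C)[C@@H](O)C[C@H]1[C@H](C)C[C@H](C=C(C)C)OC(C)=O
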